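**Retrosynthetic overview**

1. Numbering follows 1-benzofuran (O1, C2, C3, C3a, C4–C7, C7a); ring A is the carbocycle, ring B the dihydrofuran, ring C the benzoate arene.
2. The target is the unconjugated tautomer of dienone 23 (ring diene at C4=C3a and C7a=C7); it is reached last by kinetic protonation of the extended enolate at C7.
3. Key disconnection: 23 comes from the acyclic phosphonium enolate 18 by an intramolecular ester Wittig closure (C3a–C7a, ring B) followed by 6π-electrocyclisation (C5–C6, ring A). The enabling feature is that the C4 and C7 arms sit cis on the C3a=C7a enol-ether double bond of ring B, so C5=C4–C3a=C7a–C7=C6 is a locked (Z)-hexatriene.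
4. 18 is assembled from cis-epoxide 6 and the 2-methoxyallyl ylide (C3–C3a), an acylketene (O1–C7a ester) and a formyl donor (C6).
5. Ring order: C (bought), then B, then A, the last two in one operation.

Key step: step 10

Remark: the target is a 6,7-dihydroarene that can aromatise by loss of water and is expected to be less stable than its conjugated tautomer 23, so ring A is made late and handled cold and buffered. 2-Methoxyallyl bromide is taken as commercially available. Ar = 5-(methoxycarbonyl)-2-[(triisopropylsilyl)oxy]phenyl.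

**Step 1**
Reactants: 1 methyl 4-hydroxy-3-iodobenzoate
Product: 2 methyl 3-iodo-4-[(triisopropylsilyl)oxy]benzoate
Conditions: iPr3SiCl, imidazole, DMF, rt
Reagents that add atoms: chlorotriisopropylsilane, CC(C)[Si](Cl)(C(C)C)C(C)C
Why: Silyl ether formation at the phenol; the hindered silyl ether should survive the basic hypochlorite of step 4 and the amide bases of steps 6, 10 and 11, and it prevents cyclisation of the later o-alkynylphenol to a benzofuran.

**Step 2**
Reactants: 2 methyl 3-iodo-4-[(triisopropylsilyl)oxy]benzoate; 3 2-methylbut-3-yn-2-ol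
Product: 4 methyl 3-(3-hydroxy-3-methylbut-1-yn-1-yl)-4-[(triisopropylsilyl)oxy]benzoate
Conditions: PdCl2(PPh3)2 (cat.), CuI (cat.), Et3N, THF, rt
Reagents that add atoms: none
Why: Sonogashira coupling of the aryl iodide with the terminal alkyne under amine base, which leaves the aryl silyl ether and the methyl ester untouched.

**Step 3**
Reactants: 4 methyl 3-(3-hydroxy-3-methylbut-1-yn-1-yl)-4-[(triisopropylsilyl)oxy]benzoate
Product: 5 methyl 3-[(Z)-3-hydroxy-3-methylbut-1-en-1-yl]-4-[(triisopropylsilyl)oxy]benzoate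
Conditions: H2 (1 atm), Lindlar catalyst (Pd on CaCO3, poisoned with Pb(OAc)2), quinoline, EtOAc, rt
Reagents that add atoms: none
Why: Lindlar semihydrogenation adds hydrogen syn and should stop at the (Z)-alkene, the geometry needed for a cis-epoxide.

**Step 4**
Reactants: 5 methyl 3-[(Z)-3-hydroxy-3-methylbut-1-en-1-yl]-4-[(triisopropylsilyl)oxy]benzoate
Product: 6 methyl 3-[(2R,3R)-3-(2-hydroxypropan-2-yl)oxiran-2-yl]-4-[(triisopropylsilyl)oxy]benzoate (cis-epoxide)
Conditions: (R,R)-Jacobsen catalyst [Mn(salen)Cl, C36H52ClMnN2O2] (cat.), NaOCl (aq., pH 11.3), 4-phenylpyridine N-oxide, CH2Cl2, 0 °C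
Reagents that add atoms: sodium hypochlorite, [Na+].[O-]Cl
Why: Jacobsen–Katsuki epoxidation of a cis-disubstituted aryl alkene keeps the cis geometry, and the (R,R)-catalyst should give the (2R,3R)-epoxide by analogy with cis-β-methylstyrene and indene, so C2 and C3 of the target are set here under catalyst control.

**Step 5**
Reactants: 7 3-bromo-2-methoxyprop-1-ene; 8 triphenylphosphine
Product: 9 (2-methoxyprop-2-en-1-yl)triphenylphosphonium bromide
Conditions: toluene, 60 °C
Reagents that add atoms: none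
Why: SN2 quaternisation of the phosphine by the allylic bromide gives the allylic phosphonium salt.

**Step 6**
Reactants: 9 (2-methoxyprop-2-en-1-yl)triphenylphosphonium bromide; 6 methyl 3-[(2R,3R)-3-(2-hydroxypropan-2-yl)oxiran-2-yl]-4-[(triisopropylsilyl)oxy]benzoate
Product: 12 [(4S,5R)-4-Ar-5,6-dihydroxy-2-methoxy-6-methylhept-1-en-3-yl]triphenylphosphonium bromide (epimers at C3 of the chain), via phosphorus ylide 10 (not isolated), via oxido phosphonium betaine 11 (not isolated)
Conditions: KN(SiMe3)2, THF, −78 → 0 °C; 6, 0 → 45 °C; NH4Br (aq.), 0 °C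
Reagents that add atoms: ammonium bromide, [NH4+].[Br-]
Why: The allylic ylide should open the epoxide through its phosphorus-bearing carbon at the benzylic carbon with inversion (SN2 opening of an epoxide by a phosphorus ylide; the other epoxide carbon is shielded by the quaternary carbinol), which keeps the C2–O configuration and fixes the threo C2/C3 relationship that becomes trans on ring B, and mild protonation of the betaine spares the enol ether.

**Step 7**
Reactants: 13 2,2-dimethyl-1,3-dioxane-4,6-dione (Meldrum's acid); 14 3-phenylpropanoyl chloride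
Product: 15 5-(1-hydroxy-3-phenylpropylidene)-2,2-dimethyl-1,3-dioxane-4,6-dione
Conditions: pyridine, CH2Cl2, 0 °C → rt
Reagents that add atoms: none
Why: C-acylation of Meldrum's acid by the acid chloride gives the stable precursor of the acylketene.

**Step 8**
Reactants: 12 [(4S,5R)-4-Ar-5,6-dihydroxy-2-methoxy-6-methylhept-1-en-3-yl]triphenylphosphonium bromide; 15 5-(1-hydroxy-3-phenylpropylidene)-2,2-dimethyl-1,3-dioxane-4,6-dione
Product: 17 [(4S,5R)-4-Ar-6-hydroxy-2-methoxy-6-methyl-5-[(3-oxo-5-phenylpentanoyl)oxy]hept-1-en-3-yl]triphenylphosphonium bromide, via acylketene 16 (not isolated)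
Conditions: MeCN, 80 °C
Reagents that add atoms: none
Why: Thermal fragmentation of the acyl Meldrum's acid releases the acylketene, which should be trapped by the secondary hydroxyl (the tertiary one is too hindered) to form the O1–C7a ester without acid or base, so the enol ether and the salt survive.

**Step 9**
Reactants: 17 [(4S,5R)-4-Ar-6-hydroxy-2-methoxy-6-methyl-5-[(3-oxo-5-phenylpentanoyl)oxy]hept-1-en-3-yl]triphenylphosphonium bromide
Product: 18 [(4S,5R)-4-Ar-6-hydroxy-2-methoxy-6-methyl-5-{[2-(oxidomethylidene)-3-oxo-5-phenylpentanoyl]oxy}hept-1-en-3-yl]triphenylphosphonium (inner salt)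
Conditions: MgCl2, Et3N, MeCN, 0 °C; 1H-benzotriazole-1-carbaldehyde; NaHCO3 (aq.) work-up
Reagents that add atoms: 1H-benzotriazole-1-carbaldehyde, O=Cn1nnc2ccccc12
Why: Magnesium-chelated soft enolisation and C-formylation of the β-keto ester (C-acylation of a 1,3-dicarbonyl magnesium enolate) puts C6 in place, triethylamine being too weak to form the ylide, and the acidic product is isolated as its phosphonium enolate inner salt.

**Step 10**
Reactants: 18 [(4S,5R)-4-Ar-6-hydroxy-2-methoxy-6-methyl-5-{[2-(oxidomethylidene)-3-oxo-5-phenylpentanoyl]oxy}hept-1-en-3-yl]triphenylphosphonium (inner salt)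
Product: 23 methyl 3-[(2R,3R,6R)-6-hydroxy-2-(2-hydroxypropan-2-yl)-4-methoxy-7-(3-phenylpropanoyl)-2,3,5,6-tetrahydro-1-benzofuran-3-yl]-4-[(triisopropylsilyl)oxy]benzoate, via silyl enol ether salt 19 (not isolated), via phosphorus ylide 20 (not isolated), via triene 21 (not isolated), via trimethylsilyl ether 22 (not isolated)
Conditions: Me3SiCl, THF–toluene, 0 °C; KN(SiMe3)2 (1 equiv), −78 → 80 °C; then NH4F, MeOH, 0 °C
Reagents that add atoms: none
Why: Me3SiCl silylates the formyl-derived enolate oxygen, and KN(SiMe3)2 then deprotonates only the phosphonium α-carbon C3a; the ylide attacks the ester carbonyl C7a in a 5-exo-trig intramolecular Wittig reaction (the known closure of 3-acyloxyalkyl phosphonium ylides to 4,5-dihydrofurans), forming C3a=C7a and ring B with loss of Ph3P=O. This gives triene 21 with the C4 and C7 arms held cis on C3a=C7a, and thermal disrotatory 6π-electrocyclisation (closest type: cyclisation of 2-acylhexa-1,3,5-trienes) joins C5 to C6 and closes six-membered ring A. C6 is the only new stereocentre: 1,3-allylic strain between the C4 methoxy group and the C3 aryl group should tilt the methoxy group to the face away from the aryl group, which fixes the sense of the boat-like transition state, and disrotation then turns the outward silyloxy group at C6 to the face anti to the aryl group (6R). The step needs the ylide to choose the ester carbonyl over the ketone and over C6 of the push–pull alkene, which the five-membered transition state (against seven-membered alternatives), the bulk of the ylide and the donor-deactivated ketone should secure, and it needs the silyloxy group outside, which the easy E/Z equilibration of the push–pull alkene allows. NH4F in methanol removes the trimethylsilyl group on work-up, giving hydroxy dienone 23 with its ring diene at C4=C3a and C7a=C7.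

**Step 11**
Reactants: 23 methyl 3-[(2R,3R,6R)-6-hydroxy-2-(2-hydroxypropan-2-yl)-4-methoxy-7-(3-phenylpropanoyl)-2,3,5,6-tetrahydro-1-benzofuran-3-yl]-4-[(triisopropylsilyl)oxy]benzoate
Product: 26 methyl 4-hydroxy-3-[(2R,3R,6R,7R)-6-hydroxy-2-(2-hydroxypropan-2-yl)-4-methoxy-7-(3-phenylpropanoyl)-2,3,6,7-tetrahydro-1-benzofuran-3-yl]benzoate, via tripotassium trienolate 24 (not isolated), via triisopropylsilyl ether 25 (not isolated)
Conditions: KN(SiMe3)2 (3.3 equiv), THF, −78 → −40 °C; cannulate into AcOH–THF, −78 °C; then Bu4NF–AcOH, THF, 0 °C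
Reagents that add atoms: none
Why: Excess base removes both hydroxyl protons and then, next to the C6 alkoxide, a C5 proton to give the fully conjugated trienolate, in which the C6 oxygen is an alkoxide and cannot leave; kinetic protonation of this extended enolate at the α-carbon C7 (deconjugative protonation) restores C3a=C7a and C4=C5, the proton should arrive anti to the C6 alkoxide so that the acyl group ends cis to the C6 oxygen (7R), and buffered fluoride then cleaves the aryl silyl ether without strong acid or base.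

**Compound list**

1 | methyl 4-hydroxy-3-iodobenzoate | COC(=O)c1ccc(O)c(I)c1 | starting material
2 | methyl 3-iodo-4-[(triisopropylsilyl)oxy]benzoate | COC(=O)c1ccc(O[Si](C(C)C)(C(C)C)C(C)C)c(I)c1 | intermediate
3 | 2-methylbut-3-yn-2-ol | CC(C)(O)C#C | starting material
4 | methyl 3-(3-hydroxy-3-methylbut-1-yn-1-yl)-4-[(triisopropylsilyl)oxy]benzoate | COC(=O)c1ccc(O[Si](C(C)C)(C(C)C)C(C)C)c(C#CC(C)(C)O)c1 | intermediate
5 | methyl 3-[(Z)-3-hydroxy-3-methylbut-1-en-1-yl]-4-[(triisopropylsilyl)oxy]benzoate | COC(=O)c1ccc(O[Si](C(C)C)(C(C)C)C(C)C)c(/C=C\C(C)(C)O)c1 | intermediate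
6 | methyl 3-[(2R,3R)-3-(2-hydroxypropan-2-yl)oxiran-2-yl]-4-[(triisopropylsilyl)oxy]benzoate (cis) | COC(=O)c1ccc(O[Si](C(C)C)(C(C)C)C(C)C)c([C@H]2O[C@H]2C(C)(C)O)c1 | intermediate
7 | 3-bromo-2-methoxyprop-1-ene (2-methoxyallyl bromide) | COC(=C)CBr | starting material
8 | triphenylphosphine | c1ccc(cc1)P(c1ccccc1)c1ccccc1 | starting material
9 | (2-methoxyprop-2-en-1-yl)triphenylphosphonium bromide | COC(=C)C[P+](c1ccccc1)(c1ccccc1)c1ccccc1.[Br-] | intermediate
10 | (2-methoxyprop-2-en-1-ylidene)triphenylphosphorane (ylide, not isolated) | COC(=C)C=P(c1ccccc1)(c1ccccc1)c1ccccc1 | intermediate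
11 | [(4S,5R)-4-Ar-6-hydroxy-2-methoxy-6-methyl-5-oxidohept-1-en-3-yl]triphenylphosphonium (betaine, not isolated) | COC(=O)c1ccc(O[Si](C(C)C)(C(C)C)C(C)C)c([C@@H]([C@@H]([O-])C(C)(C)O)C(C(=C)OC)[P+](c2ccccc2)(c2ccccc2)c2ccccc2)c1 | intermediate
12 | [(4S,5R)-4-Ar-5,6-dihydroxy-2-methoxy-6-methylhept-1-en-3-yl]triphenylphosphonium bromide (epimers at C3) | COC(=O)c1ccc(O[Si](C(C)C)(C(C)C)C(C)C)c([C@@H]([C@@H](O)C(C)(C)O)C(C(=C)OC)[P+](c2ccccc2)(c2ccccc2)c2ccccc2)c1.[Br-] | intermediate
13 | 2,2-dimethyl-1,3-dioxane-4,6-dione (Meldrum's acid) | CC1(C)OC(=O)CC(=O)O1 | starting material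
14 | 3-phenylpropanoyl chloride | O=C(Cl)CCc1ccccc1 | starting material
15 | 5-(1-hydroxy-3-phenylpropylidene)-2,2-dimethyl-1,3-dioxane-4,6-dione | CC1(C)OC(=O)C(=C(O)CCc2ccccc2)C(=O)O1 | intermediate
16 | 5-phenylpent-1-ene-1,3-dione (acylketene, not isolated) | O=C=CC(=O)CCc1ccccc1 | intermediate
17 | [(4S,5R)-4-Ar-6-hydroxy-2-methoxy-6-methyl-5-[(3-oxo-5-phenylpentanoyl)oxy]hept-1-en-3-yl]triphenylphosphonium bromide | COC(=O)c1ccc(O[Si](C(C)C)(C(C)C)C(C)C)c([C@@H]([C@@H](OC(=O)CC(=O)CCc2ccccc2)C(C)(C)O)C(C(=C)OC)[P+](c2ccccc2)(c2ccccc2)c2ccccc2)c1.[Br-] | intermediate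
18 | [(4S,5R)-4-Ar-6-hydroxy-2-methoxy-6-methyl-5-{[2-(oxidomethylidene)-3-oxo-5-phenylpentanoyl]oxy}hept-1-en-3-yl]triphenylphosphonium (inner salt) | COC(=O)c1ccc(O[Si](C(C)C)(C(C)C)C(C)C)c([C@@H]([C@@H](OC(=O)C(=C[O-])C(=O)CCc2ccccc2)C(C)(C)O)C(C(=C)OC)[P+](c2ccccc2)(c2ccccc2)c2ccccc2)c1 | intermediate
19 | [(4S,5R)-4-Ar-6-hydroxy-2-methoxy-6-methyl-5-({3-oxo-5-phenyl-2-[(trimethylsilyloxy)methylidene]pentanoyl}oxy)hept-1-en-3-yl]triphenylphosphonium chloride (not isolated) | COC(=O)c1ccc(O[Si](C(C)C)(C(C)C)C(C)C)c([C@@H]([C@@H](OC(=O)C(=CO[Si](C)(C)C)C(=O)CCc2ccccc2)C(C)(C)O)C(C(=C)OC)[P+](c2ccccc2)(c2ccccc2)c2ccccc2)c1.[Cl-] | intermediate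
20 | ylide of 19, triphenylphosphoranylidene at C3 of the heptene chain (not isolated) | COC(=O)c1ccc(O[Si](C(C)C)(C(C)C)C(C)C)c([C@@H]([C@@H](OC(=O)C(=CO[Si](C)(C)C)C(=O)CCc2ccccc2)C(C)(C)O)C(C(=C)OC)=P(c2ccccc2)(c2ccccc2)c2ccccc2)c1 | intermediate
21 | methyl 3-[(2R,3R)-2-(2-hydroxypropan-2-yl)-4-(1-methoxyethenyl)-5-{3-oxo-5-phenyl-1-[(trimethylsilyl)oxy]pent-1-en-2-yl}-2,3-dihydrofuran-3-yl]-4-[(triisopropylsilyl)oxy]benzoate (triene, not isolated) | COC(=O)c1ccc(O[Si](C(C)C)(C(C)C)C(C)C)c([C@@H]2C(C(=C)OC)=C(O[C@H]2C(C)(C)O)C(=CO[Si](C)(C)C)C(=O)CCc2ccccc2)c1 | intermediate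
22 | 6-O-trimethylsilyl ether of 23 (not isolated) | COC(=O)c1ccc(O[Si](C(C)C)(C(C)C)C(C)C)c([C@@H]2C3=C(OC)C[C@@H](O[Si](C)(C)C)C(C(=O)CCc4ccccc4)=C3O[C@H]2C(C)(C)O)c1 | intermediate
23 | methyl 3-[(2R,3R,6R)-6-hydroxy-2-(2-hydroxypropan-2-yl)-4-methoxy-7-(3-phenylpropanoyl)-2,3,5,6-tetrahydro-1-benzofuran-3-yl]-4-[(triisopropylsilyl)oxy]benzoate | COC(=O)c1ccc(O[Si](C(C)C)(C(C)C)C(C)C)c([C@@H]2C3=C(OC)C[C@@H](O)C(C(=O)CCc4ccccc4)=C3O[C@H]2C(C)(C)O)c1 | intermediate
24 | tripotassium salt: C6 alkoxide, side-chain tertiary alkoxide and C7 exocyclic enolate of 25 (not isolated) | [K+].[K+].[K+].COC(=O)c1ccc(O[Si](C(C)C)(C(C)C)C(C)C)c([C@@H]2C3=C(O[C@H]2C(C)(C)[O-])C(=C([O-])CCc2ccccc2)[C@H]([O-])C=C3OC)c1 | intermediate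
25 | methyl 3-[(2R,3R,6R,7R)-6-hydroxy-2-(2-hydroxypropan-2-yl)-4-methoxy-7-(3-phenylpropanoyl)-2,3,6,7-tetrahydro-1-benzofuran-3-yl]-4-[(triisopropylsilyl)oxy]benzoate (not isolated) | COC(=O)c1ccc(O[Si](C(C)C)(C(C)C)C(C)C)c([C@@H]2C3=C(O[C@H]2C(C)(C)O)[C@H](C(=O)CCc2ccccc2)[C@H](O)C=C3OC)c1 | intermediate
26 | methyl 4-hydroxy-3-[(2R,3R,6R,7R)-6-hydroxy-2-(2-hydroxypropan-2-yl)-4-methoxy-7-(3-phenylpropanoyl)-2,3,6,7-tetrahydro-1-benzofuran-3-yl]benzoate | COC(=O)c1ccc(O)c([C@@H]2C3=C(O[C@H]2C(C)(C)O)[C@H](C(=O)CCc2ccccc2)[C@H](O)C=C3OC)c1 | target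

**Step count and risks**

Total step count: 11. Longest linear sequence: 9 steps (1, 2, 3, 4, 6, 8, 9, 10, 11).

The three steps most likely to fail:

Step 10. The ylide may add to the ketone carbonyl or to C6 of the silyloxymethylene group instead of the ester carbonyl. Silylation may take place on the ketone oxygen. The electrocyclisation may close with poor torquoselectivity at C6. The fallback keeps the ketone out of the ring-forming step and sets out from 12. Esterification with propiolic acid (dicyclohexylcarbodiimide, CH2Cl2, −20 °C) gives the propiolate ester F1. Addition of tert-butyldimethylsilanol to the triple bond (catalytic DABCO) gives the (E)-3-silyloxyacrylate F2. KN(SiMe3)2 (toluene, −78 → 80 °C) then triggers the same Wittig closure and electrocyclisation, now with the ester as the only electrophile, to give the dienol ether F3. Its electron-rich C7 terminus is C-acylated with 3-phenylpropanoyl chloride 14 (pyridine, CH2Cl2, −20 °C) to the silyl-protected dienone F4. HF·pyridine buffered with pyridine frees the C6 hydroxyl and the route is rejoined at 23.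

Step 11. Enolisation may occur at the side-chain CH2 instead of C5, water may be lost to the arene during the quench, and the proton may be delivered to the wrong face of C7. The fallback makes the isomerisation without base and sets out from 23. Irradiation (365 nm, CH2Cl2, −40 °C, catalytic imidazole as proton shuttle) should transfer a C5 hydrogen to the excited ketone oxygen (photoenolisation, the first stage of a photodeconjugation) to give the trienol F5. F5 ketonises by protonation at C7 and the route is rejoined at 25, which buffered Bu4NF converts to 26 as in step 11.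

Step 6. Substitution at the hindered benzylic epoxide carbon may be slow, and the ylide may react through its terminal CH2 carbon instead of the phosphorus-bearing carbon. The fallback makes the same bond by conjugate addition and sets out from 6. Bu4NF removes the silyl group to give the phenol epoxide F6. KN(SiMe3)2 (1 equiv) forms the phenoxide, which opens the epoxide to the o-quinone methide alkoxide F7. Ylide 10 adds to its unhindered exocyclic carbon, anti to the bulky dimethylcarbinol group of the neighbouring stereocentre, and NH4Br gives the phenolic phosphonium salt F8 with the same threo configuration. Silylation (iPr3SiCl, imidazole) rejoins the route at 12.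

**Further compounds**

F1 | step 10 | [(4S,5R)-4-Ar-6-hydroxy-2-methoxy-6-methyl-5-(prop-2-ynoyloxy)hept-1-en-3-yl]triphenylphosphonium bromide | COC(=O)c1ccc(O[Si](C(C)C)(C(C)C)C(C)C)c([C@@H]([C@@H](OC(=O)C#C)C(C)(C)O)C(C(=C)OC)[P+](c2ccccc2)(c2ccccc2)c2ccccc2)c1.[Br-]
F2 | step 10 | [(4S,5R)-4-Ar-5-{[(E)-3-(tert-butyldimethylsilyloxy)prop-2-enoyl]oxy}-6-hydroxy-2-methoxy-6-methylhept-1-en-3-yl]triphenylphosphonium bromide | COC(=O)c1ccc(O[Si](C(C)C)(C(C)C)C(C)C)c([C@@H]([C@@H](OC(=O)/C=C/O[Si](C)(C)C(C)(C)C)C(C)(C)O)C(C(=C)OC)[P+](c2ccccc2)(c2ccccc2)c2ccccc2)c1.[Br-]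
F3 | step 10 | methyl 3-[(2R,3R,6R)-6-(tert-butyldimethylsilyloxy)-2-(2-hydroxypropan-2-yl)-4-methoxy-2,3,5,6-tetrahydro-1-benzofuran-3-yl]-4-[(triisopropylsilyl)oxy]benzoate | COC(=O)c1ccc(O[Si](C(C)C)(C(C)C)C(C)C)c([C@@H]2C3=C(OC)C[C@@H](O[Si](C)(C)C(C)(C)C)C=C3O[C@H]2C(C)(C)O)c1
F4 | step 10 | 6-O-tert-butyldimethylsilyl ether of 23 | COC(=O)c1ccc(O[Si](C(C)C)(C(C)C)C(C)C)c([C@@H]2C3=C(OC)C[C@@H](O[Si](C)(C)C(C)(C)C)C(C(=O)CCc4ccccc4)=C3O[C@H]2C(C)(C)O)c1
F5 | step 11 | trienol tautomer of 25 (exocyclic C7=C(OH) enol, ring diene at C3a=C7a and C4=C5) | COC(=O)c1ccc(O[Si](C(C)C)(C(C)C)C(C)C)c([C@@H]2C3=C(O[C@H]2C(C)(C)O)C(=C(O)CCc2ccccc2)[C@H](O)C=C3OC)c1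
F6 | step 6 | methyl 4-hydroxy-3-[(2R,3R)-3-(2-hydroxypropan-2-yl)oxiran-2-yl]benzoate | COC(=O)c1ccc(O)c([C@H]2O[C@H]2C(C)(C)O)c1
F7 | step 6 | potassium (2R)-3-hydroxy-1-[3-(methoxycarbonyl)-6-oxocyclohexa-2,4-dien-1-ylidene]-3-methylbutan-2-olate (o-quinone methide) | [K+].COC(=O)C1=CC(=C[C@@H]([O-])C(C)(C)O)C(=O)C=C1
F8 | step 6 | [(4S,5R)-5,6-dihydroxy-4-[2-hydroxy-5-(methoxycarbonyl)phenyl]-2-methoxy-6-methylhept-1-en-3-yl]triphenylphosphonium bromide | COC(=O)c1ccc(O)c([C@@H]([C@@H](O)C(C)(C)O)C(C(=C)OC)[P+](c2ccccc2)(c2ccccc2)c2ccccc2)c1.[Br-]
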